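## The problem

The target is (2S)-2-(3,4-dihydroxyphenyl)-5,7-dihydroxy-6-(3-hydroxy-3-methylbutyl)-2,3-dihydro-4H-chromen-4-one: a flavanone with a phloroglucinol-type ring A, a dihydropyranone ring C, a catechol ring B and a hydrated prenyl chain on C6.

- **Regiochemistry.** C6 and C8 of a 5,7-dioxygenated chromanone are electronically alike, and in any open acylphloroglucinol precursor either ortho hydroxyl can close ring C. "6 and not 8" must therefore be decided by the way the rings are joined, not by a selectivity.
- **Stereochemistry.** C2 is the only stereocentre. It is benzylic and β to the C4 carbonyl, so it is lost by β-elimination of O1 from the C3 enolate (chalcone formation) under base, and also on heating with acid. No other stereocentre can control or restore it, so it must be set by a catalyst, late, with nothing basic after it.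
- **Sensitive groups.** The tertiary alcohol sits between two phenols: acid closes it onto O5 or O7 to a 2,2-dimethylchromane or dehydrates it. The catechol is oxidation-prone. The end of the route must be neutral and non-oxidising.
- **The feature that makes the key step possible.** Ring A (C4a, C5, C6, C7, C8, C8a) carries oxygen on C5, C7 and C8a, so it is the enol form of a cyclohexane-1,3,5-trione and each of its C–C bonds is a Claisen bond of a poly-β-carbonyl chain. The tertiary oxygen is joined to C7 through C(CH3)2, CH2, CH2 and C6: these five carbons and that oxygen are the six ring atoms of 6,6-dimethyltetrahydropyran-2-one with C7 as its carbonyl carbon. What remains (C8, C8a, C4a, C5 with O1, C2, C3, C4) is a 2-methyl-4-pyranone-3-carboxylate.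

## Retrosynthesis

**13 ⇒ 12 (four O–CH2Ph bonds).** The four phenols are carried as benzyl ethers; the tertiary alcohol stays free. Only neutral deprotection is admissible at the end, since acid would cyclise the chain and base would open ring C at C2. The forward step must cleave four aryl benzyl ethers without hydrogenolysis of the benzylic O1–C2 bond.

**12 ⇒ 10 + 11 (C2–C1' bond).** Cutting the aryl–C2 bond, rather than O1–C2 (oxa-Michael closure of a chalcone), makes the stereocentre by an irreversible C–C bond formation under catalyst control, on a flat achiral chromone, after all strongly basic steps. Precursor 10 has no stereocentre and ring B is the commercial boronic acid 11. The forward reaction must add an electron-rich aryl group to C2 of a 5,7-dialkoxychromone with high face selectivity.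

**10 ⇒ 9 (two O–benzyl bonds).** The phenols of 9 are masked so that the cationic palladium catalyst meets no acidic, chelating OH. The groups are the same as on ring B and cost no extra deprotection step.

**9 ⇒ 7 + 3 (C7–C8 and C5–C6 of ring A; the tertiary O–C7 bond is re-formed as a lactone).** This is the strategic cut.
- Cutting C4a–C5 or C8a–O1 leads back to a symmetric phloroglucinol and the 6/8 problem.
- Cutting the C6–side-chain bond (alkylation or cross-coupling of a 5,7-dihydroxychromone) again needs C6/C8 discrimination.
- Cutting C7–C8 and C5–C6 leaves ring C intact with O1 already on C8a, C8 as a methyl group and C5 as an ester: pyranone 7. The other piece, C6–C7 with the whole side chain, is lactone 3.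
- Chromone 9 (benzo ring, three hydroxyls, side chain in place) thus comes from two achiral, unprotected compounds of seven and eight carbons.
- The forward reaction must achieve lateral deprotonation of 7, C-acylation by a lactone, a second enolisation at the future C6, and ring closure through carbon rather than oxygen.

**7 ⇒ 4 + 5 (C3–C4 and O1–C6 of the pyranone).** C2, C3 and the ester of 7 are an acetoacetate (4). C4–C5–C6 is a formylacetyl unit, available as acid chloride 5. The forward reaction is C-acylation of a β-keto ester and acid-catalysed ring closure with loss of ethanol.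

**3 ⇒ 1 (C–CH3 bond).** The carbinol carbon comes from the ketone of keto acid 1 and a methyl Grignard reagent. The hydroxy acid 2 lactonises.

## Roads not taken

**Alternative 1:** the chalcone route (the most obvious). Cut O1–C2 and the C2–C3 π-bond: aldol condensation of a 3-alkyl-2,4,6-trihydroxyphenyl methyl ketone with a protected 3,4-dihydroxybenzaldehyde gives chalcone A1, and intramolecular oxa-Michael addition closes ring C.
- A1 has two ortho hydroxyls and both add to the enone, so the 8-substituted isomer A2 forms beside the target skeleton unless the three phenols are first differentiated by protecting groups, itself a selectivity problem.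
- The oxa-Michael addition is reversible under the conditions that promote it, so any enantioselection can erode.
- The chain must be put on by C-alkylation of an acylphloroglucinol (C/O and mono/di mixtures) and then hydrated.
- In the chosen plan O1–C8a exists before ring A, so no isomer can form, and C2 is made irreversibly.

**Alternative 2:** side chain onto the intact flavanone. Cut the C6–side-chain bond: starting from enantiopure eriodictyol A3, aromatic Claisen rearrangement of the 5-O-allyl ether A4 gives the 6-allyl flavanone A5 (C6 is the only ortho position of O5). Ruthenium-catalysed cross-metathesis to the prenyl group and Mukaiyama hydration follow.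
- The rearrangement needs heat or a Lewis acid acting on a flavanone, conditions under which ring C opens and recloses and C2 racemises.
- A Claisen–Cope shift to C8 competes.
- The sequence (protect, allylate, rearrange, metathesise, hydrate, deprotect) is longer than the chosen one.
- It starts from the chiral core of the target itself and so solves none of the ring construction.

**Alternative 3:** the same ring A annulation on a ring C that already carries the stereocentre. Cut C7–C8 and C5–C6 as in the chosen plan, but in the dihydropyranone ester A6 (from an asymmetric vinylogous aldol reaction of the protected aldehyde), and annulate with lactone 3 to give 12 directly.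
- This is two steps shorter.
- However, A6 and the flavanone product have an enolisable C3H2 next to the benzylic C2–O1 bond. The amide bases the annulation needs would trigger β-elimination of O1, whose leaving group is a stabilised 1,3-dicarbonyl enolate, so the stereocentre would be lost in the key step itself.
- In the chosen plan C2 and C3 are sp2 carbons during all strong-base chemistry and the stereocentre is made afterwards under near-neutral conditions.

Key step: step 3

Assumption: the (R)-configured pyridine–oxazoline ligand in step 5 is assigned by carrying over the facial preference this catalyst family shows for cyclic enones; if the chromone responds in the opposite sense, the (S)-ligand is used and nothing else changes.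

## Steps

Step 1
Reactants: 1 5-oxohexanoic acid
Product: 3 6,6-dimethyltetrahydro-2H-pyran-2-one, via hydroxy acid 2 (not isolated)
Conditions: MeMgBr (2.3 equiv), THF, −20 °C to rt; 2 M HCl; TsOH·H2O (cat.), CH2Cl2, rt
Reagents that add atoms: methylmagnesium bromide, C[Mg]Br
Why: Grignard addition to the ketone of the inert magnesium carboxylate, then acid-catalysed lactonisation of the δ-hydroxy acid, favoured by the gem-dimethyl group; no stereocentre is formed.

Step 2
Reactants: 4 methyl acetoacetate; 5 (E)-3-ethoxyacryloyl chloride
Product: 7 methyl 2-methyl-4-oxo-4H-pyran-3-carboxylate, via triketo ester 6 (not isolated)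
Conditions: MgCl2 (1.1 equiv), pyridine (2.2 equiv), CH2Cl2, 0 °C to rt; aq. HCl wash; then CF3CO2H, CH2Cl2, rt
Reagents that add atoms: none
Why: C-acylation of the chelated magnesium enolate of a β-keto ester by an acid chloride, then acid-catalysed 6-endo-trig addition of the acetyl enol oxygen to the β-ethoxy enone and loss of ethanol (4-pyranone synthesis from a masked 1,3,5-tricarbonyl compound).

Step 3
Reactants: 7 methyl 2-methyl-4-oxo-4H-pyran-3-carboxylate; 3 6,6-dimethyltetrahydro-2H-pyran-2-one
Product: 9 5,7-dihydroxy-6-(3-hydroxy-3-methylbutyl)-4H-chromen-4-one, via keto alcohol 8 (not isolated)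
Conditions: LiN(SiMe3)2 (1.1 equiv), THF, −78 °C; 3 (1.1 equiv), −78 to 0 °C; then LiN(i-Pr)2 (2.5 equiv), −78 °C to rt; AcOH, 0 °C
Reagents that add atoms: none
Why: Proposed new method: LiN(SiMe3)2 removes a proton from the C2-methyl group of 7, the only acidic sp3 C–H of the pyranone, giving a 2-methylene-2H-pyran-4-olate stabilised by the C4 ketone and the C3 ester; its exocyclic carbon (future C8) adds to the carbonyl of lactone 3 (future C7), and the lactol alkoxide opens because the liberated ketone 8 is at once deprotonated at the doubly activated C8–H, which also frees the tertiary alkoxide. LiN(i-Pr)2 then deprotonates the less acidic CH2 on the other side of the ketone (future C6) to a 1,3-dicarbonyl-type dianion, whose terminal carbanion attacks the neighbouring ester carbonyl (future C5) in a 6-(enolendo)-exo-trig Dieckmann closure of ring A; loss of methoxide and enolisation give the aromatic 5,7-diolate, which makes the sequence irreversible. The closest known reaction types are the Claisen acylation of the lateral anions of 2-methyl-4-pyranones and 2-methylchromones by esters, the acylation of β-dicarbonyl dianions at the terminal carbon, and the biomimetic Claisen cyclisation of 3,5,7-triketo esters to acylphloroglucinols; the use of a saturated lactone as a two-carbon partner that supplies C6, C7 and the hydroxyalkyl chain in one flask is the new element. No stereocentre is formed. The selectivity needed is C- over O-acylation in the ring closure (the enolate oxygen on C7 could lactonise onto the ester to a fused 2-pyranone): the charge-localised terminal carbanion of the dianion is the most nucleophilic site, and an enol lactone formed by O-attack can be reopened by lithium methoxide, whereas C-attack is removed from equilibrium by aromatisation. The 6-versus-8 question is settled by connectivity and not by selectivity: O1 is bonded to C8a before ring A exists, the ester carbon can only become C5 and the lactone α-carbon can only become C6. Amide bases are used because alkoxide or hydroxide would open the 4-pyranone ring by conjugate addition.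

Step 4
Reactants: 9 5,7-dihydroxy-6-(3-hydroxy-3-methylbutyl)-4H-chromen-4-one
Product: 10 5,7-bis(benzyloxy)-6-(3-hydroxy-3-methylbutyl)-4H-chromen-4-one
Conditions: BnBr (2.5 equiv), K2CO3 (3 equiv), n-Bu4NI (cat.), DMF, 60 °C
Reagents that add atoms: benzyl bromide, BrCc1ccccc1
Why: Williamson etherification; the 7-OH reacts readily and the hydrogen-bonded 5-OH on heating, while the tertiary alcohol is not deprotonated by carbonate.

Step 5
Reactants: 10 5,7-bis(benzyloxy)-6-(3-hydroxy-3-methylbutyl)-4H-chromen-4-one; 11 [3,4-bis(benzyloxy)phenyl]boronic acid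
Product: 12 (2S)-5,7-bis(benzyloxy)-2-[3,4-bis(benzyloxy)phenyl]-6-(3-hydroxy-3-methylbutyl)-2,3-dihydro-4H-chromen-4-one
Conditions: 11 (2 equiv), Pd(OCOCF3)2 (5 mol%), (R)-4-tert-butyl-2-(pyridin-2-yl)-4,5-dihydrooxazole (6 mol%), NH4PF6 (30 mol%), H2O (5 equiv), ClCH2CH2Cl, 60 °C
Reagents that add atoms: none
Why: Asymmetric conjugate addition of an arylboronic acid to a chromone with a cationic divalent palladium pyridine–oxazoline catalyst (transmetalation, enantio-determining insertion of C2=C3 into the Pd–aryl bond, protonolysis of the palladium enolate by water). The tert-butyl group of the ligand shields one face of the bound enone so that the aryl group is delivered to the face that gives (2S), and no base is present that could open the product at O1–C2.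

Step 6
Reactants: 12 (2S)-5,7-bis(benzyloxy)-2-[3,4-bis(benzyloxy)phenyl]-6-(3-hydroxy-3-methylbutyl)-2,3-dihydro-4H-chromen-4-one
Product: 13 (2S)-2-(3,4-dihydroxyphenyl)-5,7-dihydroxy-6-(3-hydroxy-3-methylbutyl)-2,3-dihydro-4H-chromen-4-one
Conditions: H2 (1 atm), 10% Pd/C, EtOAc/MeOH, rt
Reagents that add atoms: none
Why: Hydrogenolysis of four aryl benzyl ethers under neutral conditions that touch neither the acid-sensitive tertiary alcohol nor the base-sensitive C2 stereocentre; primary benzyl aryl ethers are cleaved faster than the secondary, ring-held O1–C2 bond.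

## Compound list

1 | 5-oxohexanoic acid | CC(=O)CCCC(=O)O | starting material
2 | 5-hydroxy-5-methylhexanoic acid | CC(C)(O)CCCC(=O)O | intermediate
3 | 6,6-dimethyltetrahydro-2H-pyran-2-one | CC1(C)CCCC(=O)O1 | intermediate
4 | methyl acetoacetate | CC(=O)CC(=O)OC | starting material
5 | (E)-3-ethoxyacryloyl chloride | CCO/C=C/C(=O)Cl | starting material
6 | methyl (E)-2-acetyl-5-ethoxy-3-oxopent-4-enoate | CCO/C=C/C(=O)C(C(C)=O)C(=O)OC | intermediate
7 | methyl 2-methyl-4-oxo-4H-pyran-3-carboxylate | COC(=O)c1c(C)occc1=O | intermediate
8 | methyl 2-(6-hydroxy-6-methyl-2-oxoheptyl)-4-oxo-4H-pyran-3-carboxylate | COC(=O)c1c(CC(=O)CCCC(C)(C)O)occc1=O | intermediate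
9 | 5,7-dihydroxy-6-(3-hydroxy-3-methylbutyl)-4H-chromen-4-one | CC(C)(O)CCc1c(O)cc2occc(=O)c2c1O | intermediate
10 | 5,7-bis(benzyloxy)-6-(3-hydroxy-3-methylbutyl)-4H-chromen-4-one | CC(C)(O)CCc1c(OCc3ccccc3)cc2occc(=O)c2c1OCc1ccccc1 | intermediate
11 | [3,4-bis(benzyloxy)phenyl]boronic acid | OB(O)c1ccc(OCc2ccccc2)c(OCc2ccccc2)c1 | starting material
12 | (2S)-5,7-bis(benzyloxy)-2-[3,4-bis(benzyloxy)phenyl]-6-(3-hydroxy-3-methylbutyl)-2,3-dihydro-4H-chromen-4-one | CC(C)(O)CCc1c(OCc3ccccc3)cc2c(c1OCc1ccccc1)C(=O)C[C@@H](c1ccc(OCc3ccccc3)c(OCc3ccccc3)c1)O2 | intermediate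
13 | (2S)-2-(3,4-dihydroxyphenyl)-5,7-dihydroxy-6-(3-hydroxy-3-methylbutyl)-2,3-dihydro-4H-chromen-4-one | CC(C)(O)CCc1c(O)cc2c(c1O)C(=O)C[C@@H](c1ccc(O)c(O)c1)O2 | target

## Step count and least certain steps

Total: 6 steps. Longest linear sequence: 5 steps (steps 2 to 6, from 4).

**Step 3 (key step, proposed new method).**
- What may go wrong: slow addition of the stabilised lateral anion to the lactone; ring closure through the enolate oxygen instead of carbon; the sequence stalling at the open keto alcohol because the second enolisation is incomplete; self-condensation of the pyranone anion with unreacted 7.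
- Fallback (known chemistry, ring A bought instead of built): it cannot set out from a compound of the route, since 1 to 7 serve only the annulation. It sets out from commercial 5,7-dihydroxy-4H-chromen-4-one F1 and comes back to the route at 10.
- Selective 7-O-benzylation (BnBr, K2CO3, acetone) gives 7-(benzyloxy)-5-hydroxy-4H-chromen-4-one F2. Iodination ortho to the free, hydrogen-bonded 5-OH (BnMe3N·ICl2, CaCO3, CH2Cl2/MeOH) gives 7-(benzyloxy)-5-hydroxy-6-iodo-4H-chromen-4-one F3. 5-O-Benzylation gives 5,7-bis(benzyloxy)-6-iodo-4H-chromen-4-one F4.
- B-alkyl Suzuki–Miyaura coupling (Pd(dppf)Cl2, K3PO4, THF/H2O) with 9-[3-(9-borabicyclo[3.3.1]nonan-9-yloxy)-3-methylbutyl]-9-borabicyclo[3.3.1]nonane F5, made in the flask from 2-methylbut-3-en-2-ol and two equivalents of 9-BBN-H, gives 10.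
- The price is that C6 versus C8 again rests on a selectivity (ortho-iodination) and not on connectivity.

**Step 5.**
- What may go wrong: low conversion, because C2 of a 5,7-dialkoxychromone is a weak acceptor and the 5-benzyloxy group is close to the carbonyl the catalyst must bind; protodeboronation of the electron-rich boronic acid; β-hydride elimination to the flavone; incomplete face selectivity.
- Fallback (resolution instead of asymmetric addition), from 10 back to 12: the aryl group is added without induction (Pd(OCOCF3)2, 2,2'-bipyridine, 11, aqueous medium) to give racemic 5,7-bis(benzyloxy)-2-[3,4-bis(benzyloxy)phenyl]-6-(3-hydroxy-3-methylbutyl)-2,3-dihydro-4H-chromen-4-one F6.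
- Kinetic resolution by asymmetric transfer hydrogenation (RuCl(p-cymene)(TsDPEN), the ligand enantiomer that reduces the (2R)-ketone faster, HCO2H/Et3N) converts the unwanted enantiomer into (2R,4R)-5,7-bis(benzyloxy)-2-[3,4-bis(benzyloxy)phenyl]-6-(3-hydroxy-3-methylbutyl)chroman-4-ol F7 and leaves 12.

**Step 2.**
- What may go wrong: O-acylation, or addition–elimination of the enolate at the β-carbon of the acid chloride, instead of C-acylation; oligomerisation of the acid chloride by pyridine; ring closure through the ester carbonyl.
- Fallback (formyl carbon introduced last, by Claisen formylation), from 4 back to 7: C-acetylation (AcCl, MgCl2, pyridine) gives methyl 2-acetyl-3-oxobutanoate F8.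
- Its dianion (NaH, then LiN(i-Pr)2) is formylated at a terminal methyl group with ethyl formate to give methyl 2-acetyl-3,5-dioxopentanoate F9, which cyclises to 7 on acidification.

**Step 6.**
- What may go wrong: over-reduction, i.e. hydrogenolysis of the benzylic O1–C2 bond (opening of ring C) or reduction of the C4 ketone; slow cleavage of the hindered 5-O-benzyl ether; air oxidation of the catechol during work-up.
- Fallback (fluoride-labile groups, no hydrogen), from 9 back to 13: silylation of the unchelated 7-OH (t-BuMe2SiCl, imidazole, DMF) gives 7-(tert-butyldimethylsilyloxy)-5-hydroxy-6-(3-hydroxy-3-methylbutyl)-4H-chromen-4-one F10.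
- Commercial 4-bromobenzene-1,2-diol is silylated to 4-bromo-1,2-bis(tert-butyldimethylsilyloxy)benzene F11 and converted (n-BuLi, B(OMe)3, then aqueous work-up) into [3,4-bis(tert-butyldimethylsilyloxy)phenyl]boronic acid F12.
- Conjugate addition under the conditions of step 5 gives (2S)-7-(tert-butyldimethylsilyloxy)-2-[3,4-bis(tert-butyldimethylsilyloxy)phenyl]-5-hydroxy-6-(3-hydroxy-3-methylbutyl)-2,3-dihydro-4H-chromen-4-one F13.
- Desilylation with Et3N·3HF in THF gives 13.

## Further compounds

F1 | step 3 | 5,7-dihydroxy-4H-chromen-4-one | O=c1ccoc2cc(O)cc(O)c12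
F2 | step 3 | 7-(benzyloxy)-5-hydroxy-4H-chromen-4-one | O=c1ccoc2cc(OCc3ccccc3)cc(O)c12
F3 | step 3 | 7-(benzyloxy)-5-hydroxy-6-iodo-4H-chromen-4-one | O=c1ccoc2cc(OCc3ccccc3)c(I)c(O)c12
F4 | step 3 | 5,7-bis(benzyloxy)-6-iodo-4H-chromen-4-one | O=c1ccoc2cc(OCc3ccccc3)c(I)c(OCc3ccccc3)c12
F5 | step 3 | 9-[3-(9-borabicyclo[3.3.1]nonan-9-yloxy)-3-methylbutyl]-9-borabicyclo[3.3.1]nonane | CC(C)(CCB1C2CCCC1CCC2)OB1C2CCCC1CCC2
F6 | step 5 | racemic 5,7-bis(benzyloxy)-2-[3,4-bis(benzyloxy)phenyl]-6-(3-hydroxy-3-methylbutyl)-2,3-dihydro-4H-chromen-4-one | CC(C)(O)CCc1c(OCc3ccccc3)cc2c(c1OCc1ccccc1)C(=O)CC(c1ccc(OCc3ccccc3)c(OCc3ccccc3)c1)O2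
F7 | step 5 | (2R,4R)-5,7-bis(benzyloxy)-2-[3,4-bis(benzyloxy)phenyl]-6-(3-hydroxy-3-methylbutyl)chroman-4-ol | CC(C)(O)CCc1c(OCc3ccccc3)cc2c(c1OCc1ccccc1)[C@H](O)C[C@H](c1ccc(OCc3ccccc3)c(OCc3ccccc3)c1)O2
F8 | step 2 | methyl 2-acetyl-3-oxobutanoate | CC(=O)C(C(C)=O)C(=O)OC
F9 | step 2 | methyl 2-acetyl-3,5-dioxopentanoate | CC(=O)C(C(=O)CC=O)C(=O)OC
F10 | step 6 | 7-(tert-butyldimethylsilyloxy)-5-hydroxy-6-(3-hydroxy-3-methylbutyl)-4H-chromen-4-one | CC(C)(O)CCc1c(O[Si](C)(C)C(C)(C)C)cc2occc(=O)c2c1O
F11 | step 6 | 4-bromo-1,2-bis(tert-butyldimethylsilyloxy)benzene | Brc1ccc(O[Si](C)(C)C(C)(C)C)c(O[Si](C)(C)C(C)(C)C)c1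
F12 | step 6 | [3,4-bis(tert-butyldimethylsilyloxy)phenyl]boronic acid | OB(O)c1ccc(O[Si](C)(C)C(C)(C)C)c(O[Si](C)(C)C(C)(C)C)c1
F13 | step 6 | (2S)-7-(tert-butyldimethylsilyloxy)-2-[3,4-bis(tert-butyldimethylsilyloxy)phenyl]-5-hydroxy-6-(3-hydroxy-3-methylbutyl)-2,3-dihydro-4H-chromen-4-one | CC(C)(O)CCc1c(O[Si](C)(C)C(C)(C)C)cc2c(c1O)C(=O)C[C@@H](c1ccc(O[Si](C)(C)C(C)(C)C)c(O[Si](C)(C)C(C)(C)C)c1)O2
A1 | alternative 1 | (E)-3-(3,4-dihydroxyphenyl)-1-[2,4,6-trihydroxy-3-(3-hydroxy-3-methylbutyl)phenyl]prop-2-en-1-one | CC(C)(O)CCc1c(O)cc(O)c(C(=O)/C=C/c2ccc(O)c(O)c2)c1O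
A2 | alternative 1 | racemic 2-(3,4-dihydroxyphenyl)-5,7-dihydroxy-8-(3-hydroxy-3-methylbutyl)-2,3-dihydro-4H-chromen-4-one | CC(C)(O)CCc1c(O)cc(O)c2c1OC(c1ccc(O)c(O)c1)CC2=O
A3 | alternative 2 | (2S)-2-(3,4-dihydroxyphenyl)-5,7-dihydroxy-2,3-dihydro-4H-chromen-4-one (eriodictyol) | O=C1C[C@@H](c2ccc(O)c(O)c2)Oc2cc(O)cc(O)c12
A4 | alternative 2 | (2S)-5-(allyloxy)-7-(benzyloxy)-2-[3,4-bis(benzyloxy)phenyl]-2,3-dihydro-4H-chromen-4-one | C=CCOc1cc(OCc2ccccc2)cc2c1C(=O)C[C@@H](c1ccc(OCc3ccccc3)c(OCc3ccccc3)c1)O2
A5 | alternative 2 | (2S)-6-allyl-7-(benzyloxy)-2-[3,4-bis(benzyloxy)phenyl]-5-hydroxy-2,3-dihydro-4H-chromen-4-one | C=CCc1c(OCc2ccccc2)cc2c(c1O)C(=O)C[C@@H](c1ccc(OCc3ccccc3)c(OCc3ccccc3)c1)O2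
A6 | alternative 3 | methyl (2S)-2-[3,4-bis(benzyloxy)phenyl]-6-methyl-4-oxo-3,4-dihydro-2H-pyran-5-carboxylate | COC(=O)C1=C(C)O[C@H](c2ccc(OCc3ccccc3)c(OCc3ccccc3)c2)CC1=O
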